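How much faster does product form at a fixed conversion when more precatalyst goes in? Powers of ten answer this best.

| flask | substrate | precatalyst | remark |
|---|---|---|---|
| south-east | 0.050 M | 20 µM | run made earlier |
| south-west | 0.20 M | 20 µM | run made earlier |
| west | 0.10 M | 30 µM | run made earlier |
| flask | 0.10 M | 20 µM |  |

| run | time / h | product / % | substrate / % |
|---|---|---|---|
| south-east | 0.500 | 5 | 98 |
| south-east | 0.833 | 3 | 93 |
| south-east | 1.33 | 15 | 91 |
| south-east | 2.00 | 21 | 80 |
| south-east | 3.00 | 32 | 69 |
| south-east | 5.00 | 46 | 54 |
| south-east | 8.00 | 60 | 41 |
| south-west | 1.00 | 3 | 94 |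
| south-west | 2.00 | 15 | 82 |
| south-west | 3.00 | 26 | 74 |
| south-west | 4.00 | 39 | 63 |
| south-west | 5.00 | 45 | 50 |
| south-west | 6.00 | 58 | 43 |
| south-west | 8.00 | 75 | 28 |
| west | 1.33 | 19 | 82 |
| west | 3.00 | 50 | 48 |
| west | 4.00 | 63 | 34 |
| west | 6.00 | 73 | 21 |
| west | 8.00 | 79 | 20 |

(scatter of a reading: 2 percentage points)

* factor on the rate of making product when 10 % of the substrate are converted if precatalyst is charged twice over
* factor on the rate when 10 % of the substrate are converted if precatalyst is charged at 200 µM instead

- the earlier runs were read with a standard deviation of 2 percentage points
- reactions considered so far: precatalyst <-> enzyme; substrate + enzyme -> product + enzyme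

Define the load order, or apparent order in catalyst, as the logarithm of the rate factor divided by the logarithm of the load factor, both taken at the same conversion.

Two views dispute it. The forecast's maker reads the west run against the runs at 20 µM and finds “an order near 1.9, which suggests two precatalysts form the active enzyme”. That view gives 3.5 for doubling and 50 at 200 µM, or a load order of 1.70 for the tenfold step.

I hold that each precatalyst gives one enzyme. Past the induction period, [enzyme] follows the charge, so the load order is 1. Early on, [enzyme] grows as charge times time and product as charge times time squared, so a fixed conversion comes at a time going as the inverse square root of the charge, and the load order is 0.5. The south-west run has 3 % product at 1.00 h, and the west run is past 10 % by 1.33 h, so I place this conversion near the end of the lag. I therefore commit to the midpoint, a load order of 0.750, which gives 1.68 and 5.62.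

The simulation gives 1.60 and 4.16.

    precatalyst ⇌ enzyme (K = 2.00, k = 0.0130 /min)
    substrate + enzyme → product + enzyme, rate k2*[substrate]^2.5*[enzyme]/(1 + ([substrate]/Kh2)^2.5) (0.0600 M, k = 37000 /M².5/min)

These are load orders of 0.678 and 0.619, both lower than my 0.750. The flask reaches 10 % conversion at 1.13 h, which is 1.91 times the relaxation half-life of precatalyst and enzyme, 0.592 h. At that moment 51.1 % of the flask's catalyst is precatalyst, against 33.3 % at 12.0 h.

The readings are calculated with constants of no real substance, noise included.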